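The epsilon flask makes more left-handed product in its first 0.167 d, 51.2%, than in the 2.33 d after it, 15 percentage points. Partner captures the left-handed substrate quickly, and because the yield has passed 50.0% of the charge, the rest must come over from the right-handed substrate.

in all of them: left-handed substrate 20 mM; right-handed substrate 20 mM
- epsilon: partner 60 mM; temperature 70 °C; the very flask that is asked about, followed so far
- gamma: partner 60 mM; temperature 55 °C; run made earlier
- flask: partner 60.0 mM; temperature 70 °C; time 2.5 d

| run | time / d | left-handed product / % | left-handed substrate / % |
|---|---|---|---|
| epsilon | 0.167 | 51.2 | 0.2 |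
| epsilon | 0.500 | 53.4 | 0.3 |
| epsilon | 0.833 | 58.8 | 2.1 |
| epsilon | 1.25 | 59.6 | 0 |
| epsilon | 2.08 | 65.6 | 3.9 |
| epsilon | 2.50 | 66.4 | 0.5 |
| gamma | 0.333 | 47.1 | 2.1 |
| gamma | 1.04 | 52.1 | 1.6 |
| gamma | 1.67 | 52.4 | 0 |
| gamma | 2.50 | 54.0 | 0.1 |
| gamma | 4.00 | 56.2 | 0.2 |
| gamma | 5.00 | 57.3 | 0.7 |

(readings scatter by 1 percentage point)

- partner is single-handed; left-handed substrate and right-handed substrate are mirror images of each other, charged as a racemate, each of them at the stated concentration
- left-handed product taken out counts as made
- additions bring no volume worth counting
- the handed part of partner does not stay in what it makes, so the products of the two hands are mirror images too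

- birch: at 2.5 d raise the temperature by 10 K, then wait 5.0 d
- maple: change nothing and wait 5.0 d more
- elm: at 2.5 d take out 90% of the left-handed product then present, then wait 5.0 d
- oak: at 2.5 d add partner, 100% of the amount charged, then wait 5.0 d

- left-handed product, in percent of the left-handed substrate and right-handed substrate together first charged, at 2.5 d
- what to do for the largest gain in left-handed product; "none" if nothing gains more than 2 percentage points (birch / maple / elm / oak / none)
- left-handed product present, with what was taken out counted in, in percent of the left-handed substrate and right-handed substrate together first charged, after maple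
- left-handed product present, with what was taken out counted in, in percent of the left-handed substrate and right-handed substrate together first charged, after oak

I reckon one partner per product. The charge of partner, 60 mM, less the 26.6 mM in left-handed product read at 2.50 d, leaves 33.4 mM. This is the spare partner, and it is the quantity I carry.

On paper it is more than the 13.4 mM of charge not read as left-handed product. Yet the epsilon readings gain 7.6 points in 0.666 d early and 6.8 points in 1.25 d late, so the mean creep is slower late than early. These readings do not show how much of the spare partner still stands in the epsilon flask, so I put the yield now at the last reading, 66.4%, within 1 point.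

The forecast says 66% now, 80% after maple and 88% after oak, and it picks birch: “it is the robust choice”.

The flask gives 66.6%, 67.9% after maple and 80.1% after oak. The best option is oak, which adds 14 points, against 1.4 points for maple, 1.4 points for elm and 1.2 points for birch.

    partner + left-handed substrate → left-handed product (k = 0.00950 M⁻¹ s⁻¹, Ea = 84.0 kJ mol⁻¹)
    partner + right-handed substrate → right-handed product (k = 8.49 × 10⁻⁵ M⁻¹ s⁻¹, Ea = 79.0 kJ mol⁻¹)
    left-handed substrate ⇌ achiral form (K = 0.160, k = 6.75 × 10⁻⁶ s⁻¹, Ea = 110 kJ mol⁻¹, ΔH = 26.0 kJ mol⁻¹)
    right-handed substrate ⇌ achiral form (K = 0.160, k = 6.75 × 10⁻⁶ s⁻¹, Ea = 110 kJ mol⁻¹, ΔH = 26.0 kJ mol⁻¹)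
    partner → decomposed reagent (k = 1.11 × 10⁻⁵ s⁻¹, Ea = 114 kJ mol⁻¹)
    (constants at 70 °C)

In this flask the half-life of partner by decomposition alone, 0.723 d, is shorter than the 1.2 d of right-handed substrate by its forward loss to achiral form at 0.484 d. At 2.50 d partner, the limiting reagent, stands at 1.61% of its charge while 20.0% right-handed substrate is free. Against the spare 33.4 mM stand 29.1 mM decomposed reagent, 3.33 mM right-handed product and 0.968 mM partner. In the neighbour flask charged with 24 mM partner the spare is 4.02 mM, against 3.52 mM decomposed reagent.

The earlier runs and the new flask are simulated for an exercise, and the scatter is random.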